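**Retrosynthetic overview**

1. Ring A (the cyclohexenone; C1 = C=O, C2 = CH, C3 = C–OMe, C4 = ketal carbon, C5 = CH2, C6 = CH–allyl) is closed last at C1–C2. An acyclic C6-allyl carboxylate is turned into a ketene, and its carbon C1 is attacked by the CH2 terminus (C2) of a 1-methoxyvinyl group; the protonation that ends this cascade sets C6.
2. Enabling feature: in ring A the C1 carbonyl and the C3 methoxy group form a vinylogous ester (O=C1–C2H=C3–OMe). C2 is therefore the nucleophilic β-carbon of a methyl enol ether that already carries the C3 oxygen, and because C6 bears an H, C1/C6 can pass through a ketene and C6 is re-formed under control of the C4 ketal.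
3. The mixed ketal C4 (OMe, OAr) with C5 and C6/C1 comes from a temporary donor–acceptor cyclopropane (C4–C5–C6). It is made from 2,3-dimethoxybuta-1,3-diene (which brings C2–C5 and both methoxy groups) and ethyl diazoacetate, and is opened at C4–C6 by the phenol. The enantiomers are separated once; C6 is then allylated without control.
4. The aryl part (ring B) is 2-allyl-4,5-dimethoxyphenol, from 3,4-dimethoxyphenol by O-allylation and aromatic Claisen rearrangement.
5. Order of ring formation: ring B is bought; the cyclopropane is formed and opened; ring A is formed last.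

Key step: step 8

Remark on the chemistry: with the ring A numbering above the target is (4R,6S), the C6 allyl group being cis to the C4 aryloxy group. The C4 configuration comes from a chromatographic resolution (step 5); the (R)-enantiomer would be assigned by X-ray analysis of a derivative or by VCD.

**Route**

Step 1
Reactants: 1 3,4-dimethoxyphenol
Product: 2 4-(allyloxy)-1,2-dimethoxybenzene
Conditions: allyl bromide, K2CO3, acetone, reflux
Reagents that add atoms: allyl bromide, C=CCBr
Why: Williamson ether synthesis (SN2 of the phenoxide on the allylic bromide); no stereocenter is formed.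

Step 2
Reactants: 2 4-(allyloxy)-1,2-dimethoxybenzene
Product: 3 2-allyl-4,5-dimethoxyphenol
Conditions: N,N-diethylaniline, 200 °C, sealed tube
Reagents that add atoms: none
Why: Aromatic Claisen rearrangement ([3,3]) followed by tautomerization; the allyl group should go to the free ortho position that is not flanked by a methoxy group, and no stereocenter is formed.

Step 3
Reactants: 4 2,3-dimethoxybuta-1,3-diene (3 equiv), 5 ethyl diazoacetate
Product: 6 ethyl 2-methoxy-2-(1-methoxyethenyl)cyclopropane-1-carboxylate (racemic, cis/trans mixture)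
Conditions: Rh2(OAc)4 (1 mol %), slow addition of 5, CH2Cl2, 0 °C to rt
Reagents that add atoms: none
Why: Rhodium-carbenoid cyclopropanation of an electron-rich enol ether double bond, with excess diene to favor mono-addition; both stereocenters of 6 disappear in step 4, so no control is needed.

Step 4
Reactants: 6 ethyl 2-methoxy-2-(1-methoxyethenyl)cyclopropane-1-carboxylate, 3 2-allyl-4,5-dimethoxyphenol
Product: 7 ethyl 4-[4,5-dimethoxy-2-(prop-2-en-1-yl)phenoxy]-4,5-dimethoxyhex-5-enoate (racemic)
Conditions: pyridinium p-toluenesulfonate (5 mol %), 4 Å MS, CH2Cl2, −20 to 0 °C; then Et3N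
Reagents that add atoms: none
Why: Acid-catalysed ring-opening of a donor–acceptor (2-alkoxy) cyclopropane ester by an O–H nucleophile: the bond between donor and acceptor carbon breaks, the phenol oxygen should capture the oxocarbenium ion kinetically at the OMe-bearing carbon, and the ester enol tautomerizes; the ketal carbon is formed racemic.

Step 5
Reactants: 7 ethyl 4-[4,5-dimethoxy-2-(prop-2-en-1-yl)phenoxy]-4,5-dimethoxyhex-5-enoate (racemic)
Product: 8 ethyl (4R)-4-[4,5-dimethoxy-2-(prop-2-en-1-yl)phenoxy]-4,5-dimethoxyhex-5-enoate
Conditions: preparative HPLC, amylose tris(3,5-dimethylphenylcarbamate) stationary phase, hexane/2-propanol, 0.1 % Et3N, rt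
Reagents that add atoms: none
Why: Resolution of enantiomers by chromatography on a chiral stationary phase; this fixes the absolute configuration of the ketal carbon (C4 of ring A), which no later step touches, and the basic modifier protects the acid-labile ketal.

Step 6
Reactants: 8 ethyl (4R)-4-[4,5-dimethoxy-2-(prop-2-en-1-yl)phenoxy]-4,5-dimethoxyhex-5-enoate
Product: 9 ethyl (4R)-4-[4,5-dimethoxy-2-(prop-2-en-1-yl)phenoxy]-4,5-dimethoxy-2-(prop-2-en-1-yl)hex-5-enoate (both C2 epimers)
Conditions: LiN(iPr)2 (commercial solution, 1.05 equiv), THF, −78 °C; allyl bromide, −78 °C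
Reagents that add atoms: allyl bromide, C=CCBr
Why: Ester enolate alkylation (SN2 on allyl bromide); C2 (the future C6) is formed without control on purpose because step 8 erases and re-sets it, and the low temperature should keep the γ-aryloxy enolate intact.

Step 7
Reactants: 9 ethyl (4R)-4-[4,5-dimethoxy-2-(prop-2-en-1-yl)phenoxy]-4,5-dimethoxy-2-(prop-2-en-1-yl)hex-5-enoate
Product: 10 potassium (4R)-4-[4,5-dimethoxy-2-(prop-2-en-1-yl)phenoxy]-4,5-dimethoxy-2-(prop-2-en-1-yl)hex-5-enoate (both C2 epimers)
Conditions: KOH (1.05 equiv), EtOH/H2O, rt to 40 °C; evaporation and azeotropic drying, no acidification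
Reagents that add atoms: potassium hydroxide, [K+].[OH-]
Why: Ester saponification (BAc2); ketal and enol ether are stable to base, and isolation as the salt avoids a free γ-ketal acid that could cleave its own ketal.

Step 8
Reactants: 10 potassium (4R)-4-[4,5-dimethoxy-2-(prop-2-en-1-yl)phenoxy]-4,5-dimethoxy-2-(prop-2-en-1-yl)hex-5-enoate
Product: 14 (4R,6S)-4-[4,5-dimethoxy-2-(prop-2-en-1-yl)phenoxy]-3,4-dimethoxy-6-(prop-2-en-1-yl)cyclohex-2-en-1-one (CNP0352100.2), via mixed sulfonic anhydride 11 (not isolated), via ketene 12 (not isolated), via ammonium enolate 13 (not isolated)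
Conditions: TsCl (1.2 equiv), Et3N (4 equiv), MeCN/toluene, 0.005 M, 0 to 45 °C
Reagents that add atoms: none
Why: Proposed new method: TsCl should turn the carboxylate into mixed anhydride 11 and Et3N should eliminate tosylate to give the allyl-substituted ketene 12 (C6 is erased, so both epimers of 10 converge); the ketene carbon C1 is then attacked by the CH2 terminus (C2) of the 1-methoxyvinyl group, the oxocarbenium–enolate zwitterion loses its acidified C2 proton to Et3N to give the cross-conjugated enolate 13, and C-protonation at C6 by Et3NH+ gives the vinylogous ester. The closest known reactions are the generation of ketenes from carboxylic acids with TsCl/Et3N for intramolecular ketene cycloadditions, the stepwise zwitterionic addition of ketenes to enol ethers, and the C-acylation of enol ethers by acyl chlorides to β-alkoxy enones. Ring A is closed in a 6-endo-trig mode at the enol ether (C2 and C3 both end up in the ring) onto the sp carbon of the ketene; collapse of the zwitterion to a cyclobutanone is disfavoured because it would give a bicyclo[2.2.0]hexanone, whose donor–acceptor bond would reopen to the same zwitterion. C4 is not touched, and C6 is set by kinetic protonation of 13 on the face opposite the C4 aryloxy group, which is expected to sit pseudoaxial (the better σ* acceptor aligned with the dienolate π system), so that H enters trans and the allyl group ends cis to OAr, that is 6S. The step needs chemoselectivity for the enol ether over the two allyl alkenes and over ketene dimerization, secured by the electron-rich 1,1-disubstituted enol ether held three atoms from C6 and by high dilution; the regiochemistry of the vinylogous ester is fixed because the C3 oxygen is methylated before the ring exists.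

**Compound list**

1 | 3,4-dimethoxyphenol | COc1ccc(O)cc1OC | starting material
2 | 4-(allyloxy)-1,2-dimethoxybenzene | C=CCOc1ccc(OC)c(OC)c1 | intermediate
3 | 2-allyl-4,5-dimethoxyphenol | C=CCc1cc(OC)c(OC)cc1O | intermediate
4 | 2,3-dimethoxybuta-1,3-diene | C=C(OC)C(=C)OC | starting material
5 | ethyl diazoacetate | CCOC(=O)C=[N+]=[N-] | starting material
6 | ethyl 2-methoxy-2-(1-methoxyethenyl)cyclopropane-1-carboxylate (racemic, cis/trans mixture) | CCOC(=O)C1CC1(OC)C(=C)OC | intermediate
7 | ethyl 4-[4,5-dimethoxy-2-(prop-2-en-1-yl)phenoxy]-4,5-dimethoxyhex-5-enoate (racemic) | C=CCc1cc(OC)c(OC)cc1OC(C(=C)OC)(OC)CCC(=O)OCC | intermediate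
8 | ethyl (4R)-4-[4,5-dimethoxy-2-(prop-2-en-1-yl)phenoxy]-4,5-dimethoxyhex-5-enoate | C=CCc1cc(OC)c(OC)cc1O[C@](C(=C)OC)(OC)CCC(=O)OCC | intermediate
9 | ethyl (4R)-4-[4,5-dimethoxy-2-(prop-2-en-1-yl)phenoxy]-4,5-dimethoxy-2-(prop-2-en-1-yl)hex-5-enoate (both C2 epimers) | C=CCc1cc(OC)c(OC)cc1O[C@](C(=C)OC)(OC)CC(CC=C)C(=O)OCC | intermediate
10 | potassium (4R)-4-[4,5-dimethoxy-2-(prop-2-en-1-yl)phenoxy]-4,5-dimethoxy-2-(prop-2-en-1-yl)hex-5-enoate (both C2 epimers) | C=CCc1cc(OC)c(OC)cc1O[C@](C(=C)OC)(OC)CC(CC=C)C(=O)[O-].[K+] | intermediate
11 | (4R)-4-[4,5-dimethoxy-2-(prop-2-en-1-yl)phenoxy]-4,5-dimethoxy-2-(prop-2-en-1-yl)hex-5-enoic 4-methylbenzenesulfonic anhydride | C=CCc1cc(OC)c(OC)cc1O[C@](C(=C)OC)(OC)CC(CC=C)C(=O)OS(=O)(=O)c1ccc(C)cc1 | intermediate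
12 | (4R)-4-[4,5-dimethoxy-2-(prop-2-en-1-yl)phenoxy]-4,5-dimethoxy-2-(prop-2-en-1-yl)hexa-1,5-dien-1-one (ketene) | C=CCc1cc(OC)c(OC)cc1O[C@](C(=C)OC)(OC)CC(CC=C)=C=O | intermediate
13 | triethylammonium (4R)-4-[4,5-dimethoxy-2-(prop-2-en-1-yl)phenoxy]-4,5-dimethoxy-2-(prop-2-en-1-yl)cyclohexa-1,5-dien-1-olate | C=CCc1cc(OC)c(OC)cc1O[C@]1(OC)CC(CC=C)=C([O-])C=C1OC.CC[NH+](CC)CC | intermediate
14 | (4R,6S)-4-[4,5-dimethoxy-2-(prop-2-en-1-yl)phenoxy]-3,4-dimethoxy-6-(prop-2-en-1-yl)cyclohex-2-en-1-one (CNP0352100.2) | C=CCc1cc(OC)c(OC)cc1O[C@]1(OC)C[C@H](CC=C)C(=O)C=C1OC | target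

**Step count and risks**

Total step count: 8. Longest linear sequence: 7 steps (1, 2, 4, 5, 6, 7, 8).

Steps most likely to fail:

1. Step 8 (Proposed new method). What may go wrong: poor facial selectivity in the protonation of enolate 13 at C6, because both half-chair conformers of 13 may be populated, so that the C6 epimer accompanies 14. Fallback (known chemistry, thermodynamic recycling instead of kinetic control): setting out from 10, the cyclization is run as in step 8 and the mixture of 14 and its C6 epimer, (4R,6R)-4-[4,5-dimethoxy-2-(prop-2-en-1-yl)phenoxy]-3,4-dimethoxy-6-(prop-2-en-1-yl)cyclohex-2-en-1-one F1, is separated on silica. F1 is re-equilibrated at C6 through its enolate with catalytic KOtBu in tBuOH/THF at 0 °C (base-mediated α-epimerization of a ketone) and separated again, so the path comes back to the route at 14.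

2. Step 4. What may go wrong: acid-promoted drift of the kinetic ketal, by re-ionization of 7 and capture at the CH2 terminus, by addition of a second phenol to the enol ether, or by rearrangement of vinylcyclopropane 6 to a cyclopentene. Fallback: a non-acidic radical–polar crossover replaces steps 3 and 4. Compounds 4 and 3 and ethyl bromoacetate are coupled under visible-light photoredox catalysis (fac-Ir(ppy)3, 2,6-lutidine, MeCN, blue LEDs). The ester radical adds to a CH2 terminus of 4, the resulting α-methoxyallyl radical is oxidized to the oxocarbenium ion, and this is trapped by 3 at the OMe-bearing carbon (three-component oxyalkylation of an enol ether, a known reaction type). The path sets out from 4 and 3 and comes back at 7; no new compound lies on it (F0).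

3. Step 6. What may go wrong: the γ-aryloxy ester enolate may displace aryloxide from the ketal carbon (3-exo-tet closure to a cyclopropane, loss of the ketal) or condense with unreacted ester before it is allylated. Fallback: allylation before the ketal exists. Setting out from 6, the cyclopropane ester enolate (LiN(iPr)2, THF, −78 °C) is alkylated with allyl bromide to ethyl 2-methoxy-2-(1-methoxyethenyl)-1-(prop-2-en-1-yl)cyclopropane-1-carboxylate F2. Ring-opening with 3 as in step 4 gives ethyl 4-[4,5-dimethoxy-2-(prop-2-en-1-yl)phenoxy]-4,5-dimethoxy-2-(prop-2-en-1-yl)hex-5-enoate as all four stereoisomers F3. The two (4R) isomers are collected together on the chiral phase of step 5, and the path comes back at 9.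

**Further compounds**

F1 | step 8 | (4R,6R)-4-[4,5-dimethoxy-2-(prop-2-en-1-yl)phenoxy]-3,4-dimethoxy-6-(prop-2-en-1-yl)cyclohex-2-en-1-one | C=CCc1cc(OC)c(OC)cc1O[C@]1(OC)C[C@@H](CC=C)C(=O)C=C1OC
F0 | step 4 | none | none
F2 | step 6 | ethyl 2-methoxy-2-(1-methoxyethenyl)-1-(prop-2-en-1-yl)cyclopropane-1-carboxylate (racemic, cis/trans mixture) | CCOC(=O)C1(CC=C)CC1(OC)C(=C)OC
F3 | step 6 | ethyl 4-[4,5-dimethoxy-2-(prop-2-en-1-yl)phenoxy]-4,5-dimethoxy-2-(prop-2-en-1-yl)hex-5-enoate (all four stereoisomers) | C=CCc1cc(OC)c(OC)cc1OC(C(=C)OC)(OC)CC(CC=C)C(=O)OCC
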